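All runs were generated by integration on assumed constants; the scatter is artificial.

Late in the autumn run, at 8.00 h, you read 46% tris adduct and 0% bis adduct. Keep a ledger of the substrate charged. One coupling partner makes first product, and a second makes bis adduct. There the molecule meets a fork: a further partner makes tris adduct, or it decomposes. At a given partner concentration B, the step to tris adduct is pseudo-first-order in bis adduct, so the chance p of tris adduct is p = B/(B + H), where H is a fork level still to be read. The whole substrate charge as tris adduct takes 30.0 mM of partner.

| flask | substrate | coupling partner | remark | time |
|---|---|---|---|---|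
| spring | 10 mM | 20 mM | run made earlier |  |
| noon | 10 mM | 28 mM | run made earlier |  |
| autumn | 10 mM | 44 mM | run made earlier |  |
| oak | 10 mM | 20.0 mM (fed, over 8.0 h) | all else is in the flask from the start; the feed brings no volume worth counting | 12 h |
| ash | 10 mM (fed, over 8.0 h) | 20.0 mM | all else is in the flask from the start; the feed brings no volume worth counting | 12 h |
| maple | 10 mM | 20.0 mM | everything together at the start | 12 h |

| run | time / h | tris adduct / % | bis adduct / % |
|---|---|---|---|
| spring | 0.667 | 1 | 10 |
| spring | 2.00 | 7 | 11 |
| spring | 3.00 | 9 | 9 |
| spring | 5.00 | 10 | 6 |
| spring | 8.00 | 11 | 4 |
| noon | 1.33 | 11 | 19 |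
| noon | 3.00 | 19 | 9 |
| noon | 4.00 | 20 | 6 |
| noon | 6.00 | 21 | 1 |
| noon | 8.00 | 24 | 0 |
| autumn | 0.667 | 12 | 26 |
| autumn | 2.00 | 37 | 11 |
| autumn | 3.00 | 39 | 6 |
| autumn | 5.00 | 41 | 0 |
| autumn | 8.00 | 46 | 0 |

(scatter of a reading: 1.5 percentage points)

- in percentages every species weighs as the substrate in it: one idle adduct counts as two
- for tris adduct the idle adduct is counted in
- the earlier runs were read with a standard deviation of 1.5 percentage points
- candidate steps: substrate + coupling partner -> first product; coupling partner + first product -> bis adduct; coupling partner + bis adduct -> tris adduct; bis adduct -> decomposed reagent; substrate + tris adduct <-> idle adduct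
- in an amount of tris adduct, one idle adduct counts as one tris adduct

1. the best flask by share of tris adduct in tris adduct plus bis adduct; "all alike" if 1.5 percentage points covers them all (oak / ash / maple / all alike)
2. share of tris adduct in tris adduct plus bis adduct at the end, oak
3. share of tris adduct in tris adduct plus bis adduct at the end, ash
4. share of tris adduct in tris adduct plus bis adduct at the end, maple

Close the autumn books roughly. Enter the remaining 54.0% as decomposed, though some may still be substrate or first product. For autumn, take the charge less two partners per substrate, 24.0 mM, as a rough partner level at the fork. That reads 28.2 mM for H, the fork level, the partner concentration at which bis adduct has even chances.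

Maple repeats the spring recipe. Spring's bis adduct falls from 6% to 4% between its last readings. That pace, carried on, gives an estimate of 2.33% at 12 h. With tris adduct held at 11%, your share for maple is 82.5%.

The forecast, holding that “bis is mostly lost by decomposition”, gives 67% for oak, 92% for ash and 87% for maple, which is above your figure. It names ash as best.

The flasks give 74.5% for oak, 88.4% for ash and 93.8% for maple, so maple is best.

    substrate + coupling partner → first product (k = 1.53 /M/min)
    coupling partner + first product → bis adduct (k = 0.953 /M/min)
    coupling partner + bis adduct → tris adduct (k = 0.617 /M/min)
    bis adduct → decomposed reagent (k = 0.0214 /min)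
    substrate + tris adduct ⇌ idle adduct, settled at all times (K = 161 /M)

In oak, partner averaged 3.13 mM over the first 8.0 h, so the estimate of p is 9.99%. At 8.00 h, oak holds 10.2% of tris adduct in tris adduct plus decomposed reagent. In ash, from 8.00 h to 12.0 h, the mean of the two partner levels at those times is 3.51 mM, so the estimate of p is 11.1%. Tris adduct takes 8.82% of what tris adduct and decomposed reagent gain in ash over those hours. Taking away the decomposition of bis adduct turns the gap in share between maple and oak most: it falls from 19 percentage points to 3.2 points.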